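# Proposed synthesis of CNP0179824.8 (compound 14) by annulation of ring A onto a ring-B silyl enol ether

Skeletal atoms are numbered as in a tetralin: C1 carries the aryl group, C2 carries C9', C3 carries C9, then C4, C4a, C5 to C8 and C8a.

## Analysis of the target

Target 14 is a cyclolignan of the 1-aryltetralin type. Ring A is a benzene ring fused through C4a and C8a with H at C5, OMe at C6, OH at C7 and H at C8; ring B (C1, C2, C3, C4, C4a, C8a) is saturated and carries a 4-hydroxy-3-methoxyphenyl group at C1 and hydroxymethyl groups at C2 (C9') and C3 (C9). The three stereocentres are contiguous and are (1R,2S,3R): the aryl group is trans to the C2 hydroxymethyl group, and the two hydroxymethyl groups are cis to each other. This cis C2/C3 relation separates 14 from the all-trans isolariciresinol series and cannot be reached by equilibrating a C2/C3 diester, which would drift to trans. The sensitive groups are two guaiacol-type phenols that oxidise easily, the doubly benzylic C1–H, and a cis 1,4-diol that can close to a tetrahydrofuran under acid. The synthesis is hard because C1 must be trans to C2 while C2 and C3 stay cis, on a ring with few handles, and because the last steps must tolerate free phenols. The strategy rests on ring A: between C4a and C8a it shows H, OMe, O, H on C5 to C8, which is the pattern a four-carbon α-methoxy vinyl methyl ketone leaves when it is annulated onto a ring-B ketone at C8a; and a ring B with oxygen at C8a, a nucleophilic C4a, the C1 aryl and a cis C2/C3 pair is what a [4+2] cycloaddition of a 2-silyloxy-1-aryl diene with a butenolide gives.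

## Retrosynthetic reasoning

**14 ⇒ 13 (O–benzyl bond).** The pendant phenol is unmasked last. A benzyl ether is chosen because it survives organomagnesium addition, Lewis acids, a quinone oxidant and hydride reduction, and because it is removed by hydrogenolysis under neutral conditions that leave the cis diol and the C1–H alone.

**13 ⇒ 12 (two C–O bonds of the diol become one lactone).** C9 is taken back to a lactone carbonyl and C9' to the lactone CH2–O. A cis-fused γ-lactone is the preferred ring fusion, so the cis C2/C3 relation is stored where it cannot drift to trans. Because both carbons end as CH2OH, the orientation of the lactone is irrelevant to the target. The forward step is a hydride reduction.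

**12 ⇒ 7 + 9 (C4a–C5 and C8–C8a; the key disconnection).** Cutting these two bonds removes ring A and leaves its four carbons C5 to C8, with both oxygens already in place, as enone 9. This turns the problem of a regiodefined tetrasubstituted arene into one of connectivity: which carbon of ring B is the nucleophile and which is the carbonyl. The ring-B partner is silyl enol ether 7, with the double bond between C4a and C8a. A Friedel–Crafts cut at C1–C8a was not taken, because it would need a cation at C1 next to the lactone and would leave the regiochemistry of attack on the arene to chance. In the forward direction 7 must add through C4a to the CH2 of 9 to give diketone 10. The methyl ketone of 10 must then condense onto the C8a carbonyl to give enone 11, and 11 must be dehydrogenated to the phenol. On the way C1, next to the C8a carbonyl, can relax from cis to trans relative to C2.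

**7 ⇒ 5 + 6 (C1–C2 and C3–C4).** The cyclohexene of 7, with its enol ether double bond between C4a and C8a, is the retron of a Diels–Alder reaction of siloxydiene 5 with butenolide 6. The cis alkene of 6 gives the cis C2/C3 pair, and a chiral Lewis acid bound to 6 selects its face and so the absolute configuration of both centres. The silyloxy group makes the aryl-bearing terminus of 5 the nucleophilic one, so it bonds to the β-carbon of 6 and C9' ends on C2. The endo mode puts the aryl group cis to the lactone; this is corrected in the key step, so the cycloaddition only has to control the face of 6.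

**5 ⇒ 4 ⇒ 3 ⇒ 1.** Diene 5 is the silyl enol ether of benzyl vinyl ketone 4, which has only one enolisable position. Enone 4 is cut between the carbonyl carbon and the vinyl group: a vinyl organometallic adds once to N-methoxy-N-methylamide 3. Amide 3 comes from commercial acid 1 through acyl imidazolide 2.

**9 ⇒ 8.** Enone 9 is the enol ether formed by acid-catalysed elimination from commercial ketal 8; only the ketal methyl group can lose a proton, so one alkene results.

## Alternatives that were turned down

**Alternative 1: anodic coupling of a tethered bis-cinnamate.** The cuts are C2–C3 and C1–C8a, leading back to two 5-bromoferulate units joined by threo-butane-2,3-diol (enantiomer giving the 1R,2S product), A1. Constant-current oxidation at graphite (MeOH, LiClO4, 2,6-lutidine) would couple the two α-carbons, and one arene would then attack the other quinone methide to give the diol-bridged trans-1-aryl-1,2-dihydronaphthalene diester A2.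
- For it: it is biomimetic and very short, both arenes come with the right oxygenation from ferulic acid, and the trans C1/C2 relation follows from the cyclisation itself. On step count to the carbon skeleton and on C1 control it is stronger than the chosen route.
- Against it: C3 is still sp2 in A2. The cis C2/C3 relation, the one feature that defines this target, would be left to a late hydrogenation of the C3–C4 alkene, whose two faces are contested by the pseudoaxial C1 aryl and the C2 ester inside an eight-membered dilactone. Two bromine atoms must be removed, and the absolute configuration depends on induction from a flexible tether in a radical coupling with competing coupling modes.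
- Comparison: the chosen route is longer but fixes C2 and C3 as a cis-fused lactone from the moment they are formed.

**Alternative 2: syn bis(methoxycarbonylation) of a C2–C3 alkene.** The cuts are C2–C9' and C3–C9, leading back to the 1-aryl-1,4-dihydronaphthalene A3. A divalent palladium catalyst, Pd(O2CCF3)2 with an aryl diimine ligand, p-benzoquinone, CO and MeOH would add two ester groups syn across the alkene on the face away from the aryl group, giving diester A4.
- For it: one syn addition sets C2 and C3 cis to each other and trans to C1, exactly as required, and the end game is as short as the chosen one. On the logic of relative stereocontrol it is stronger than the chosen route, which relies on an equilibration at C1.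
- Against it: the difficulty moves into A3. Its C1 stereocentre is doubly benzylic and allylic in a skipped diene, so a palladium hydride or trace base can move the alkene into conjugation and erase C1, and the oxidising medium favours aromatisation to the arylnaphthalene. A3 would also need its own asymmetric synthesis, with ring A built separately, and the face selectivity hangs on a single allylic substituent.
- Comparison: the chosen route draws its absolute configuration from a catalytic Diels–Alder reaction on robust substrates and keeps C1 adjustable until ring A is aromatic.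

**Alternative 3: photoenol Diels–Alder assembly of ring B.** The cuts are C1–C2 and C3–C4, leading back to 2-benzylbenzaldehyde A5 and (E)-enoate A6. Irradiation at 365 nm would give the hydroxy-ortho-quinodimethane, which Ti(OiPr)4 and a TADDOL-type diol would bring together with A6 to give the 4-hydroxy-1-aryltetralin A7.
- For it: it is convergent, both arenes come from vanillin-type pieces, ring B and its stereocentres arise in one step, and C1 and C2 come out directly as in the target under catalyst control. For C1 it is stronger than the chosen route.
- Against it: the (E)-enoate makes C2 and C3 trans. C3 would have to be inverted against the thermodynamic preference, and the C4 hydroxyl, the silyl ether and the ester all need extra operations, so the end game is several steps longer.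
- Comparison: the chosen route pays with an uncertain equilibration at C1 but obtains the cis C2/C3 pair intrinsically from a cyclic cis dienophile.

Key step: step 6

Assumption: the sense of induction in step 4 is taken from the α-C–H···O binding model for a cationic oxazaborolidine on the lactone carbonyl; the (R)-catalyst is written, and its mirror image from (S)-diphenylprolinol is used instead if the adduct proves to be the antipode.

## Route

Step 1
Reactants: 1 [4-(benzyloxy)-3-methoxyphenyl]acetic acid
Product: 3 2-[4-(benzyloxy)-3-methoxyphenyl]-N-methoxy-N-methylacetamide, via acyl imidazolide 2 (not isolated)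
Conditions: CDI, CH2Cl2, rt; then MeNH(OMe)·HCl, rt
Reagents that add atoms: N,O-dimethylhydroxylamine hydrochloride, CNOC.Cl; 1,1'-carbonyldiimidazole, O=C(n1ccnc1)n1ccnc1 (its imidazole stays only in intermediate 2)
Why: Activation of the acid as the acyl imidazolide and aminolysis by the hydroxylamine salt is a standard amide coupling; the conditions are neutral, the benzyl ether is inert and there is no stereocentre to lose.

Step 2
Reactants: 3 2-[4-(benzyloxy)-3-methoxyphenyl]-N-methoxy-N-methylacetamide
Product: 4 1-[4-(benzyloxy)-3-methoxyphenyl]but-3-en-2-one
Conditions: CH2=CHMgBr, THF, −20 to 0 °C; inverse quench into cold 1 M HCl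
Reagents that add atoms: vinylmagnesium bromide, C=C[Mg]Br
Why: Weinreb ketone synthesis: the magnesium chelate of the tetrahedral adduct holds until the quench, so one vinyl group is added. Quenching into cold acid keeps the released N,O-dimethylhydroxylamine protonated so that it cannot add to the enone; 4 is used at once.

Step 3
Reactants: 4 1-[4-(benzyloxy)-3-methoxyphenyl]but-3-en-2-one
Product: 5 tert-butyl({(1Z)-1-[4-(benzyloxy)-3-methoxyphenyl]buta-1,3-dien-2-yl}oxy)dimethylsilane
Conditions: TBSOTf, Et3N, CH2Cl2, 0 °C; filtration through Et3N-deactivated silica
Reagents that add atoms: tert-butyldimethylsilyl trifluoromethanesulfonate, CC(C)(C)[Si](C)(C)OS(=O)(=O)C(F)(F)F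
Why: Soft enolisation with a silyl triflate and a tertiary amine at the only enolisable position, the benzylic CH2. The (Z) enol ether (aryl and silyloxy cis, aryl trans to vinyl) is expected because it avoids allylic strain between aryl and vinyl, and it leaves the aryl group on the outside of the diene so that the s-cis conformer is accessible.

Step 4
Reactants: 5 tert-butyl({(1Z)-1-[4-(benzyloxy)-3-methoxyphenyl]buta-1,3-dien-2-yl}oxy)dimethylsilane; 6 furan-2(5H)-one
Product: 7 (3aS,4S,7aR)-4-[4-(benzyloxy)-3-methoxyphenyl]-5-[(tert-butyldimethylsilyl)oxy]-3a,4,7,7a-tetrahydro-2-benzofuran-1(3H)-one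
Conditions: (R)-1-(o-tolyl)-3,3-diphenyltetrahydro-1H,3H-pyrrolo[1,2-c][1,3,2]oxazaborole·Tf2NH (20 mol%), CH2Cl2, −78 to −40 °C; Et3N quench
Reagents that add atoms: none
Why: Catalytic enantioselective Diels–Alder reaction of a 2-silyloxy diene with an α,β-unsaturated lactone activated by a cationic oxazaborolidine. The silyloxy group makes C1 the nucleophilic terminus, so C1 bonds to the β-carbon of 6 and C4 to the α-carbon; the cis alkene gives the cis ring fusion, and the catalyst shields one face of 6 and so sets C2 and C3 absolutely. The endo mode places the aryl group cis to the lactone, a provisional configuration at C1 that step 6 revises.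

Step 5
Reactants: 8 3,3-dimethoxybutan-2-one
Product: 9 3-methoxybut-3-en-2-one
Conditions: TsOH·H2O (1 mol%), hydroquinone (trace), neat, 140 °C, MeOH distilled off; then distillation
Reagents that add atoms: none
Why: Acid-catalysed elimination of methanol from a ketal through the oxocarbenium ion; only the ketal methyl group can lose a proton, and removing methanol by distillation drives the equilibrium. The enone is kept cold with inhibitor and used freshly distilled.

Step 6
Reactants: 7 (3aS,4S,7aR)-4-[4-(benzyloxy)-3-methoxyphenyl]-5-[(tert-butyldimethylsilyl)oxy]-3a,4,7,7a-tetrahydro-2-benzofuran-1(3H)-one; 9 3-methoxybut-3-en-2-one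
Product: 12 (3aS,4R,9aR)-4-[4-(benzyloxy)-3-methoxyphenyl]-6-hydroxy-7-methoxy-3a,4,9,9a-tetrahydronaphtho[2,3-c]furan-1(3H)-one, via Michael adduct diketone 10 (not isolated), via annulated enone 11 (not isolated)
Conditions: 9, TiCl4, CH2Cl2, −78 °C; aq. NaHCO3, crude into PhMe; pyrrolidine (30 mol%), AcOH (30 mol%), 50 °C; 1 M HCl wash, crude into 1,4-dioxane; DDQ (1.0 equiv), TsOH (cat.), 0 °C to rt
Reagents that add atoms: none
Why: Stage one is a Mukaiyama–Michael addition: TiCl4 chelates the carbonyl and methoxy oxygens of 9, which withdraws the methoxy lone pair from the alkene and restores the electrophilicity of its CH2 terminus, and 7 can react only through C4a, so C4a–C5 forms and the quench gives diketone 10. Stage two is the aldol half of a Robinson annulation: the pyrrolidine enamine of the methyl ketone (C8) adds to the C8a carbonyl in a 6-(enolendo)-exo-trig closure of ring A and dehydration gives enone 11; closure from C6 would make a four-membered ring and the bridged aldol from C1 onto C7 is reversible. C1, the one stereocentre this step sets, is benzylic and α to the C8a carbonyl in 10 and vinylogous to the C7 carbonyl in 11, so it epimerises under the amine–acid buffer; the endo cycloaddition left the aryl group on the concave face of the cis-fused lactone, and thermodynamic control should move it to the convex face, trans to C9'. Stage three is a quinone dehydrogenation of a cyclohexenone: acid-catalysed enolisation toward C6 gives an electron-rich 2-methoxy dienol, DDQ takes hydride from C5, and the cyclohexadienone tautomerises to the C7 phenol, after which C1 is no longer enolisable and its configuration is fixed. The closest known chemistry is the Lewis-acid Robinson annulation of silyl enol ethers with vinyl ketones followed by DDQ aromatisation of the resulting enone. C4a and C6 are stereocentres only in 10 and 11 and vanish on aromatisation, while C2 and C3 are untouched because the lactone α-position is not enolised by this weakly basic buffer. The selectivity the step needs is the placement of OMe at C6 and OH at C7, and connectivity secures it: from C4a, 9 delivers C5, C6 with its methoxy group, C7 with its oxygen and C8 in that order. Chemoselectivity in the oxidation is sought by removing the amine first (its dienamine would aromatise to an arylamine) and by using one equivalent of DDQ, since the product is a 4-alkylguaiacol that excess oxidant would attack.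

Step 7
Reactants: 12 (3aS,4R,9aR)-4-[4-(benzyloxy)-3-methoxyphenyl]-6-hydroxy-7-methoxy-3a,4,9,9a-tetrahydronaphtho[2,3-c]furan-1(3H)-one
Product: 13 (6R,7S,8R)-8-[4-(benzyloxy)-3-methoxyphenyl]-6,7-bis(hydroxymethyl)-3-methoxy-5,6,7,8-tetrahydronaphthalen-2-ol
Conditions: LiAlH4 (3 equiv), THF, 0 °C to rt; aqueous Rochelle salt work-up
Reagents that add atoms: none
Why: Hydride reduction of a γ-lactone to the 1,4-diol; no stereocentre is touched, the phenol only consumes one hydride as its phenoxide, and the benzyl ether and arenes are inert. The neutral work-up avoids acid-promoted closure of the cis diol to a tetrahydrofuran.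

Step 8
Reactants: 13 (6R,7S,8R)-8-[4-(benzyloxy)-3-methoxyphenyl]-6,7-bis(hydroxymethyl)-3-methoxy-5,6,7,8-tetrahydronaphthalen-2-ol
Product: 14 (6R,7S,8R)-8-(4-hydroxy-3-methoxyphenyl)-6,7-bis(hydroxymethyl)-3-methoxy-5,6,7,8-tetrahydronaphthalen-2-ol
Conditions: H2 (1 atm), 10% Pd/C, EtOAc–MeOH, rt
Reagents that add atoms: none
Why: Hydrogenolysis of a benzyl aryl ether over palladium on carbon; nothing else in 13 is reducible under these conditions, and the neutral medium leaves the three stereocentres and the diol as they are.

## Compound list

1 | [4-(benzyloxy)-3-methoxyphenyl]acetic acid (O-benzylhomovanillic acid, commercial) | COc1cc(CC(=O)O)ccc1OCc1ccccc1 | starting material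
2 | acyl imidazolide, 1-{[4-(benzyloxy)-3-methoxyphenyl]acetyl}-1H-imidazole (not isolated) | COc1cc(CC(=O)n2ccnc2)ccc1OCc1ccccc1 | intermediate
3 | 2-[4-(benzyloxy)-3-methoxyphenyl]-N-methoxy-N-methylacetamide | COc1cc(CC(=O)N(C)OC)ccc1OCc1ccccc1 | intermediate
4 | 1-[4-(benzyloxy)-3-methoxyphenyl]but-3-en-2-one | COc1cc(CC(=O)C=C)ccc1OCc1ccccc1 | intermediate
5 | tert-butyl({(1Z)-1-[4-(benzyloxy)-3-methoxyphenyl]buta-1,3-dien-2-yl}oxy)dimethylsilane | COc1cc(/C=C(\O[Si](C)(C)C(C)(C)C)C=C)ccc1OCc1ccccc1 | intermediate
6 | furan-2(5H)-one | O=C1OCC=C1 | starting material
7 | (3aS,4S,7aR)-4-[4-(benzyloxy)-3-methoxyphenyl]-5-[(tert-butyldimethylsilyl)oxy]-3a,4,7,7a-tetrahydro-2-benzofuran-1(3H)-one (all-cis endo adduct) | COc1cc([C@H]2C(O[Si](C)(C)C(C)(C)C)=CC[C@@H](C(=O)O4)[C@H]2C4)ccc1OCc1ccccc1 | intermediate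
8 | 3,3-dimethoxybutan-2-one | CC(=O)C(C)(OC)OC | starting material
9 | 3-methoxybut-3-en-2-one | C=C(OC)C(C)=O | intermediate
10 | Michael adduct diketone, (3aS,4S,7aR)-4-[4-(benzyloxy)-3-methoxyphenyl]-6-(2-methoxy-3-oxobutyl)hexahydro-2-benzofuran-1,5-dione, mixture at C4a and C6 of the tetralin numbering (not isolated) | COc1cc([C@H]2C(=O)C(CC(OC)C(C)=O)C[C@@H](C(=O)O4)[C@H]2C4)ccc1OCc1ccccc1 | intermediate
11 | annulated enone, (3aS,4R,9aR)-4-[4-(benzyloxy)-3-methoxyphenyl]-7-methoxy-3a,4,8,8a,9,9a-hexahydronaphtho[2,3-c]furan-1,6(3H,7H)-dione, C1 equilibrated to trans, mixture at C4a and C6 of the tetralin numbering (not isolated) | COc1cc([C@@H]2C3=CC(=O)C(OC)CC3C[C@@H](C(=O)O4)[C@H]2C4)ccc1OCc1ccccc1 | intermediate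
12 | (3aS,4R,9aR)-4-[4-(benzyloxy)-3-methoxyphenyl]-6-hydroxy-7-methoxy-3a,4,9,9a-tetrahydronaphtho[2,3-c]furan-1(3H)-one | COc1cc([C@@H]2c3cc(O)c(OC)cc3C[C@@H](C(=O)O4)[C@H]2C4)ccc1OCc1ccccc1 | intermediate
13 | (6R,7S,8R)-8-[4-(benzyloxy)-3-methoxyphenyl]-6,7-bis(hydroxymethyl)-3-methoxy-5,6,7,8-tetrahydronaphthalen-2-ol | COc1cc([C@@H]2c3cc(O)c(OC)cc3C[C@@H](CO)[C@H]2CO)ccc1OCc1ccccc1 | intermediate
14 | (6R,7S,8R)-8-(4-hydroxy-3-methoxyphenyl)-6,7-bis(hydroxymethyl)-3-methoxy-5,6,7,8-tetrahydronaphthalen-2-ol | COc1cc([C@@H]2c3cc(O)c(OC)cc3C[C@@H](CO)[C@H]2CO)ccc1O | target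

## Step count and least certain steps

Total: 8 steps. Longest linear sequence: 7 steps from 1 (steps 1 to 4 and 6 to 8); step 5 is a one-step side branch.

**Step 6 (key step).** The most likely failure is in the first bond formation. Enone 9 is a captodative alkene whose CH2 terminus is deactivated by the α-methoxy group, so under TiCl4 self-condensation of 9 or protodesilylation of 7 may outrun the conjugate addition. Two further hazards lie in the same sequence:
- incomplete epimerisation at C1 before aromatisation, since the preference for the trans isomer rests on a conformational argument;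
- over-oxidation by DDQ at the benzylic positions para to oxygen.

The fallback sets out from 7 and comes back at 11. Compound 7 is annulated with methyl vinyl ketone under the same two stages (TiCl4; then pyrrolidine and AcOH), the textbook case. This passes through the 3-oxobutyl diketone F1 to the ring-A-unsubstituted enone F2, which is isolated and, if necessary, equilibrated at C1 with DBU. Kinetic enolisation at C6 (LDA, TMSCl, THF, −78 °C) gives the cross-conjugated trimethylsilyl dienol ether F3. Rubottom oxidation (mCPBA, NaHCO3, CH2Cl2; then citric acid) gives the 6-hydroxy enone F4. O-Methylation (Me3OBF4, 1,8-bis(dimethylamino)naphthalene, CH2Cl2) gives 11, which is dehydrogenated to 12 as in the third stage of step 6. If DDQ over-oxidises, the isolated 11 can instead be aromatised by bromination and dehydrobromination with CuBr2 and LiBr in MeCN.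

**Step 4.** Three things may go wrong:
- low reactivity of the weak dienophile 6, so that acid-mediated loss of the enol silane competes;
- insufficient face discrimination by the catalyst;
- regiochemical leakage, because the aryl and silyloxy groups of 5 direct to opposite termini.

A regioisomeric adduct must be removed by chromatography at 7 or 12, because after step 7 it would converge on the enantiomer of 13. The fallback sets out from 5 and comes back at 13, with auxiliary control in place of catalyst control. Thermal cycloaddition of 5 (toluene, 90 °C) with (5S)-5-[(1S,2R,5S)-menthyloxy]furan-2(5H)-one F5 should give the menthyloxy adduct F6. The acetal substituent blocks one face, so the diene adds anti to it; C2 and C3 then have the configuration of 7, and regioisomers are separable constitutional isomers. F6 is taken through step 6 unchanged, via the menthyloxy diketone F7 and the menthyloxy enone F8 (neither isolated), to the menthyloxy lactone phenol F9. LiAlH4 then reduces both the lactone carbonyl and the masked aldehyde at C9', releasing menthol and giving 13. The acylal has to survive TiCl4 at −78 °C; the chelated enone is expected to react first.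

**Step 2.** The risks are deprotonation of the benzylic CH2 of 3 by the Grignard reagent, conjugate addition of the liberated N,O-dimethylhydroxylamine to 4 during the quench, and polymerisation of 4 on concentration. The fallback sets out from 1 and comes back at 4. Oxalyl chloride with catalytic DMF converts 1 to [4-(benzyloxy)-3-methoxyphenyl]acetyl chloride F10. An acyl Stille coupling with tributyl(vinyl)stannane and the zerovalent palladium complex Pd(PPh3)4 in THF at 50 °C then gives 4 under neutral conditions with no amine present.

## Further compounds

F1 | step 6 | (3aS,4S,7aR)-4-[4-(benzyloxy)-3-methoxyphenyl]-6-(3-oxobutyl)hexahydro-2-benzofuran-1,5-dione (mixture at the side-chain-bearing carbon) | COc1cc([C@H]2C(=O)C(CCC(C)=O)C[C@@H](C(=O)O4)[C@H]2C4)ccc1OCc1ccccc1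
F2 | step 6 | (3aS,4R,9aR)-4-[4-(benzyloxy)-3-methoxyphenyl]-3a,4,8,8a,9,9a-hexahydronaphtho[2,3-c]furan-1,6(3H,7H)-dione (mixture at C8a) | COc1cc([C@@H]2C3=CC(=O)CCC3C[C@@H](C(=O)O4)[C@H]2C4)ccc1OCc1ccccc1
F3 | step 6 | trimethylsilyl dienol ether of F2 (silyloxy at C7 of the tetralin numbering, double bonds C6–C7 and C8–C8a) | COc1cc([C@@H]2C3=CC(O[Si](C)(C)C)=CCC3C[C@@H](C(=O)O4)[C@H]2C4)ccc1OCc1ccccc1
F4 | step 6 | 6-hydroxy enone, the O-demethyl analogue of 11 (mixture at C4a and C6 of the tetralin numbering) | COc1cc([C@@H]2C3=CC(=O)C(O)CC3C[C@@H](C(=O)O4)[C@H]2C4)ccc1OCc1ccccc1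
F5 | step 4 | (5S)-5-{[(1S,2R,5S)-2-isopropyl-5-methylcyclohexyl]oxy}furan-2(5H)-one | O=C1C=C[C@@H](O[C@H]2C[C@@H](C)CC[C@@H]2C(C)C)O1
F6 | step 4 | (3S,3aS,4S,7aR)-4-[4-(benzyloxy)-3-methoxyphenyl]-5-[(tert-butyldimethylsilyl)oxy]-3-{[(1S,2R,5S)-2-isopropyl-5-methylcyclohexyl]oxy}-3a,4,7,7a-tetrahydro-2-benzofuran-1(3H)-one | COc1cc([C@H]2C(O[Si](C)(C)C(C)(C)C)=CC[C@@H](C(=O)O4)[C@H]2[C@H]4O[C@H]5C[C@@H](C)CC[C@@H]5C(C)C)ccc1OCc1ccccc1
F7 | step 4 | menthyloxy analogue of diketone 10 (menthyloxy on C9', mixture at C4a and C6) | COc1cc([C@H]2C(=O)C(CC(OC)C(C)=O)C[C@@H](C(=O)O4)[C@H]2[C@H]4O[C@H]5C[C@@H](C)CC[C@@H]5C(C)C)ccc1OCc1ccccc1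
F8 | step 4 | menthyloxy analogue of enone 11 (menthyloxy on C9', mixture at C4a and C6) | COc1cc([C@@H]2C3=CC(=O)C(OC)CC3C[C@@H](C(=O)O4)[C@H]2[C@H]4O[C@H]5C[C@@H](C)CC[C@@H]5C(C)C)ccc1OCc1ccccc1
F9 | step 4 | menthyloxy analogue of lactone phenol 12 (menthyloxy on C9') | COc1cc([C@@H]2c3cc(O)c(OC)cc3C[C@@H](C(=O)O4)[C@H]2[C@H]4O[C@H]5C[C@@H](C)CC[C@@H]5C(C)C)ccc1OCc1ccccc1
F10 | step 2 | [4-(benzyloxy)-3-methoxyphenyl]acetyl chloride | COc1cc(CC(=O)Cl)ccc1OCc1ccccc1
A1 | alternative 1 | threo-butane-2,3-diyl bis[(2E)-3-(3-bromo-4-hydroxy-5-methoxyphenyl)prop-2-enoate] (one enantiomer; tether stereochemistry not shown here or in A2) | COc1cc(/C=C/C(=O)OC(C)C(C)OC(=O)/C=C/c2cc(Br)c(O)c(OC)c2)cc(Br)c1O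
A2 | alternative 1 | diol-bridged trans-1-aryl-1,2-dihydronaphthalene-2,3-dicarboxylate (eight-membered dilactone, bromine at C8 and on the pendant ring) | COc1cc([C@@H]2c3c(Br)c(O)c(OC)cc3C=C(C(=O)OC(C)C(C)O6)[C@H]2C6=O)cc(Br)c1O
A3 | alternative 2 | 7-(benzyloxy)-1-[4-(benzyloxy)-3-methoxyphenyl]-6-methoxy-1,4-dihydronaphthalene, C1 as in 14 | COc1cc([C@@H]2c3cc(OCc5ccccc5)c(OC)cc3CC=C2)ccc1OCc1ccccc1
A4 | alternative 2 | dimethyl 7-(benzyloxy)-1-[4-(benzyloxy)-3-methoxyphenyl]-6-methoxy-1,2,3,4-tetrahydronaphthalene-2,3-dicarboxylate, esters cis to each other and trans to the aryl group | COc1cc([C@@H]2c3cc(OCc5ccccc5)c(OC)cc3C[C@@H](C(=O)OC)[C@H]2C(=O)OC)ccc1OCc1ccccc1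
A5 | alternative 3 | 4-(benzyloxy)-2-[4-(benzyloxy)-3-methoxybenzyl]-5-methoxybenzaldehyde | O=Cc1cc(OC)c(OCc2ccccc2)cc1Cc1ccc(OCc2ccccc2)c(OC)c1
A6 | alternative 3 | methyl (2E)-4-[(tert-butyldimethylsilyl)oxy]but-2-enoate | COC(=O)/C=C/CO[Si](C)(C)C(C)(C)C
A7 | alternative 3 | methyl 6-(benzyloxy)-4-[4-(benzyloxy)-3-methoxyphenyl]-3-{[(tert-butyldimethylsilyl)oxy]methyl}-1-hydroxy-7-methoxy-1,2,3,4-tetrahydronaphthalene-2-carboxylate (C1 and C2 of the tetralin numbering as in 14, C3 opposite) | COc1cc([C@@H]2c3cc(OCc4ccccc4)c(OC)cc3[C@H](O)[C@H](C(=O)OC)[C@H]2CO[Si](C)(C)C(C)(C)C)ccc1OCc1ccccc1
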